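**Strategy.** With prostanoid numbering (ring C8–C12, ketone C9, bromine on C10, carbinol C12), the α-bromoenone C9(=O)–C10(Br)=C11H is read as the product of a dibromocarbene ring expansion. C10 is inserted into the C9–C11 bond of a cyclobutanone silyl enol ether, so the cyclopentenone grows from a four-membered ring and the bromine arrives with the new carbon. Because the ring neighbours of C12 (C8, C11) are then both methylenes, the precursor is a mirror-symmetric 3-silyloxy-3-octenylcyclobutanone, and a chiral lithium amide fixes C12 by choosing one methylene. The 5E,7Z-dienylidene is then attached at C8 through a chelation-controlled Z-enol triflate and a Suzuki coupling.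

Key step: step 7

Assumption: the route is written for the lithium amide enantiomer that gives enol ether 9 in the configuration drawn.

**Step 1**
Reactants: 1 (2Z)-oct-2-en-1-ol
Product: 2 (2Z)-1-chlorooct-2-ene
Conditions: N-chlorosuccinimide, Me2S, CH2Cl2, −20 → 0 °C
Reagents that add atoms: N-chlorosuccinimide, O=C1CCC(=O)N1Cl
Why: Corey–Kim chlorination displaces the alkoxysulfonium ion by chloride in an SN2 reaction at the primary carbon, so neither allylic transposition nor loss of the Z geometry is expected.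

**Step 2**
Reactants: 2 (2Z)-1-chlorooct-2-ene; 3 3-(benzyloxy)cyclobutan-1-one
Product: 5 3-(benzyloxy)-1-[(2Z)-oct-2-en-1-yl]cyclobutan-1-ol (cis/trans mixture), via (2Z)-oct-2-enylbarium chloride 4 (not isolated)
Conditions: activated barium (Ba*, from BaI2 and lithium biphenylide), THF, −78 °C; then 3, −78 °C; aq. NH4Cl
Reagents that add atoms: none
Why: Carbonyl allylation with an allylic barium reagent takes place at the α-carbon with retention of the Z double bond at −78 °C, so the linear octenyl carbinol should form directly; the cis/trans relation to the benzyloxy carbon is irrelevant because that carbon becomes the ketone.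

**Step 3**
Reactants: 5 3-(benzyloxy)-1-[(2Z)-oct-2-en-1-yl]cyclobutan-1-ol
Product: 6 {3-(benzyloxy)-1-[(2Z)-oct-2-en-1-yl]cyclobutoxy}triethylsilane
Conditions: Et3SiOTf, 2,6-lutidine, CH2Cl2, −78 → 0 °C
Reagents that add atoms: triethylsilyl trifluoromethanesulfonate, CC[Si](CC)(CC)OS(=O)(=O)C(F)(F)F
Why: O-Silylation with a silyl triflate and a hindered pyridine base is the standard way to protect a tertiary alcohol.

**Step 4**
Reactants: 6 {3-(benzyloxy)-1-[(2Z)-oct-2-en-1-yl]cyclobutoxy}triethylsilane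
Product: 7 3-[(2Z)-oct-2-en-1-yl]-3-(triethylsilyloxy)cyclobutan-1-ol (cis/trans mixture)
Conditions: LiDBB (lithium 4,4′-di-tert-butylbiphenylide), THF, −78 °C; aq. NH4Cl
Reagents that add atoms: none
Why: Reductive debenzylation by an arene radical anion cleaves the benzylic C–O bond and should leave the isolated Z-alkene and the silyl ether untouched.

**Step 5**
Reactants: 7 3-[(2Z)-oct-2-en-1-yl]-3-(triethylsilyloxy)cyclobutan-1-ol
Product: 8 3-[(2Z)-oct-2-en-1-yl]-3-(triethylsilyloxy)cyclobutan-1-one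
Conditions: Dess–Martin periodinane, NaHCO3, CH2Cl2, 23 °C
Reagents that add atoms: none
Why: Buffered Dess–Martin oxidation of the secondary alcohol should give the achiral, mirror-symmetric cyclobutanone without loss of the β-silyloxy group.

**Step 6**
Reactants: 8 3-[(2Z)-oct-2-en-1-yl]-3-(triethylsilyloxy)cyclobutan-1-one
Product: 9 triethyl({(1S)-1-[(2Z)-oct-2-en-1-yl]-3-(trimethylsilyloxy)cyclobut-2-en-1-yl}oxy)silane
Conditions: chiral lithium bis(1-phenylethyl)amide (from the C2-symmetric amine and n-BuLi) of the sense that gives the (1S) product, Me3SiCl present from the start (in situ quench), THF, −100 °C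
Reagents that add atoms: chlorotrimethylsilane, C[Si](C)(C)Cl
Why: Enantioselective deprotonation of a prochiral 3-substituted cyclobutanone by a chiral lithium amide removes a proton from one of the two enantiotopic α-methylenes, so reagent control makes C12 a stereocentre (S in 9, the centre that is 12R in the target), while the immediate O-silylation suppresses β-elimination of the silyloxy group.

**Step 7**
Reactants: 9 triethyl({(1S)-1-[(2Z)-oct-2-en-1-yl]-3-(trimethylsilyloxy)cyclobut-2-en-1-yl}oxy)silane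
Product: 11 (4S)-2-bromo-4-[(2Z)-oct-2-en-1-yl]-4-(triethylsilyloxy)cyclopent-2-en-1-one, via dibromobicyclo[2.1.0]pentane 10 (not isolated)
Conditions: CHBr3, KOtBu, pentane, −40 → 23 °C; aq. NaHCO3
Reagents that add atoms: bromoform, BrC(Br)Br
Why: Dibromocarbene from bromoform and KOtBu adds in a [2+1] cheletropic manner to the electron-rich enol ether bond C9=C11, which closes the cyclopropane of 10; the strained 1-siloxybicyclo[2.1.0]pentane then opens by disrotatory cyclopropyl-to-allyl cleavage of the former C9–C11 bond with loss of the endo bromide, and the siloxyallyl cation gives its trimethylsilyl group to bromide, so the four-membered ring becomes the 2-bromocyclopentenone with C10 and its bromine in place. The closest known reaction type is the dihalocarbene ring enlargement of cyclic silyl enol ethers to 2-halo-2-cycloalkenones and of cyclobutenes to 2,3-dihalocyclopentenes. No new stereocentre survives (the ring-fusion centres of 10 are destroyed) and no bond to C12 is broken, so the configuration from step 6 is carried over. The step needs chemoselectivity for the enol ether over the Z-dialkyl alkene, which the far higher nucleophilicity of the silyl enol ether towards the electrophilic carbene should secure, and the regiochemistry is fixed by the position of the enol ether double bond.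

**Step 8**
Reactants: 11 (4S)-2-bromo-4-[(2Z)-oct-2-en-1-yl]-4-(triethylsilyloxy)cyclopent-2-en-1-one
Product: 12 (4R,5Z)-2-bromo-5-(hydroxymethylidene)-4-[(2Z)-oct-2-en-1-yl]-4-(triethylsilyloxy)cyclopent-2-en-1-one
Conditions: LiN(SiMe3)2 (2.2 equiv), THF, −78 °C; HCO2CH2CF3; aq. NH4Cl
Reagents that add atoms: 2,2,2-trifluoroethyl formate, O=COCC(F)(F)F
Why: Kinetic enolisation is possible only at C8, and Claisen-type C-formylation of this cross-conjugated enolate gives the hydrogen-bonded Z-enol, the C12 silyloxy group not being expelled because that would create a cyclopentadienone.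

**Step 9**
Reactants: 12 (4R,5Z)-2-bromo-5-(hydroxymethylidene)-4-[(2Z)-oct-2-en-1-yl]-4-(triethylsilyloxy)cyclopent-2-en-1-one
Product: 13 (Z)-{(2R)-4-bromo-2-[(2Z)-oct-2-en-1-yl]-5-oxo-2-(triethylsilyloxy)cyclopent-3-en-1-ylidene}methyl trifluoromethanesulfonate
Conditions: LiN(SiMe3)2, Et2O–toluene, −78 °C; Tf2O
Reagents that add atoms: trifluoromethanesulfonic anhydride, O=S(=O)(OS(=O)(=O)C(F)(F)F)C(F)(F)F
Why: O-Sulfonylation of the lithium chelate of the β-ketoaldehyde, in which the formyl oxygen is held cis to the C9 carbonyl and away from the crowded C12, should give the Z-enol triflate and so fix the later 7Z geometry.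

**Step 10**
Reactants: 14 methyl hex-5-ynoate
Product: 15 methyl (5E)-6-(4,4,5,5-tetramethyl-1,3,2-dioxaborolan-2-yl)hex-5-enoate
Conditions: pinacolborane, Cp2Zr(H)Cl (cat.), Et3N (cat.), CH2Cl2, 23 °C
Reagents that add atoms: pinacolborane, CC1(C)OBOC1(C)C
Why: Zirconocene-hydride-catalysed syn hydroboration of the terminal alkyne places boron on the terminal carbon and gives the E-alkenylboronate, and the methyl ester is tolerated.

**Step 11**
Reactants: 13 (Z)-{(2R)-4-bromo-2-[(2Z)-oct-2-en-1-yl]-5-oxo-2-(triethylsilyloxy)cyclopent-3-en-1-ylidene}methyl trifluoromethanesulfonate; 15 methyl (5E)-6-(4,4,5,5-tetramethyl-1,3,2-dioxaborolan-2-yl)hex-5-enoate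
Product: 16 methyl (5E,7Z)-7-{(2R)-4-bromo-2-[(2Z)-oct-2-en-1-yl]-5-oxo-2-(triethylsilyloxy)cyclopent-3-en-1-ylidene}hept-5-enoate
Conditions: Pd(PPh3)4 (cat.), aq. K3PO4, THF, 0 → 23 °C
Reagents that add atoms: none
Why: Suzuki–Miyaura coupling proceeds with retention at both sp2 carbons, so 7Z and 5E are transferred, and zerovalent palladium should insert into the vinylogous acyl triflate at room temperature much faster than into the sluggish C–Br bond of the α-bromoenone.

**Step 12**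
Reactants: 16 methyl (5E,7Z)-7-{(2R)-4-bromo-2-[(2Z)-oct-2-en-1-yl]-5-oxo-2-(triethylsilyloxy)cyclopent-3-en-1-ylidene}hept-5-enoate
Product: 17 methyl (5E,7Z)-7-{(2R)-4-bromo-2-hydroxy-2-[(2Z)-oct-2-en-1-yl]-5-oxocyclopent-3-en-1-ylidene}hept-5-enoate
Conditions: HF·pyridine, pyridine, THF, 0 → 23 °C
Reagents that add atoms: none
Why: Buffered fluoride-mediated desilylation cleaves the tertiary triethylsilyl ether under conditions that should spare the ester, the vinyl bromide and the cross-conjugated dienone.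

**Step 13**
Reactants: 17 methyl (5E,7Z)-7-{(2R)-4-bromo-2-hydroxy-2-[(2Z)-oct-2-en-1-yl]-5-oxocyclopent-3-en-1-ylidene}hept-5-enoate
Product: 18 methyl (5E,7Z)-7-{(2R)-2-acetoxy-4-bromo-2-[(2Z)-oct-2-en-1-yl]-5-oxocyclopent-3-en-1-ylidene}hept-5-enoate
Conditions: Ac2O, DMAP, CH2Cl2, 23 °C
Reagents that add atoms: acetic anhydride, CC(=O)OC(C)=O
Why: DMAP-catalysed acylation of the tertiary alcohol should give the acetate without touching C12 or the alkene geometries.

**Compound list**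
1 | (2Z)-oct-2-en-1-ol | CCCCC/C=C\CO | starting material
2 | (2Z)-1-chlorooct-2-ene | CCCCC/C=C\CCl | intermediate
3 | 3-(benzyloxy)cyclobutan-1-one | O=C1CC(OCc2ccccc2)C1 | starting material
4 | (2Z)-oct-2-enylbarium chloride | CCCCC/C=C\C[Ba]Cl | intermediate
5 | 3-(benzyloxy)-1-[(2Z)-oct-2-en-1-yl]cyclobutan-1-ol (cis/trans mixture) | CCCCC/C=C\CC1(O)CC(OCc2ccccc2)C1 | intermediate
6 | {3-(benzyloxy)-1-[(2Z)-oct-2-en-1-yl]cyclobutoxy}triethylsilane | CCCCC/C=C\CC1(O[Si](CC)(CC)CC)CC(OCc2ccccc2)C1 | intermediate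
7 | 3-[(2Z)-oct-2-en-1-yl]-3-(triethylsilyloxy)cyclobutan-1-ol (cis/trans mixture) | CCCCC/C=C\CC1(O[Si](CC)(CC)CC)CC(O)C1 | intermediate
8 | 3-[(2Z)-oct-2-en-1-yl]-3-(triethylsilyloxy)cyclobutan-1-one | CCCCC/C=C\CC1(O[Si](CC)(CC)CC)CC(=O)C1 | intermediate
9 | triethyl({(1S)-1-[(2Z)-oct-2-en-1-yl]-3-(trimethylsilyloxy)cyclobut-2-en-1-yl}oxy)silane | CCCCC/C=C\C[C@@]1(O[Si](CC)(CC)CC)C=C(O[Si](C)(C)C)C1 | intermediate
10 | (3S)-5,5-dibromo-3-[(2Z)-oct-2-en-1-yl]-3-(triethylsilyloxy)-1-(trimethylsilyloxy)bicyclo[2.1.0]pentane (cyclopropane on either face) | CCCCC/C=C\C[C@@]1(O[Si](CC)(CC)CC)C2C(Br)(Br)C2(O[Si](C)(C)C)C1 | intermediate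
11 | (4S)-2-bromo-4-[(2Z)-oct-2-en-1-yl]-4-(triethylsilyloxy)cyclopent-2-en-1-one | CCCCC/C=C\C[C@@]1(O[Si](CC)(CC)CC)C=C(Br)C(=O)C1 | intermediate
12 | (4R,5Z)-2-bromo-5-(hydroxymethylidene)-4-[(2Z)-oct-2-en-1-yl]-4-(triethylsilyloxy)cyclopent-2-en-1-one | CCCCC/C=C\C[C@@]1(O[Si](CC)(CC)CC)C=C(Br)C(=O)/C1=C\O | intermediate
13 | (Z)-{(2R)-4-bromo-2-[(2Z)-oct-2-en-1-yl]-5-oxo-2-(triethylsilyloxy)cyclopent-3-en-1-ylidene}methyl trifluoromethanesulfonate | CCCCC/C=C\C[C@@]1(O[Si](CC)(CC)CC)C=C(Br)C(=O)/C1=C\OS(=O)(=O)C(F)(F)F | intermediate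
14 | methyl hex-5-ynoate | COC(=O)CCCC#C | starting material
15 | methyl (5E)-6-(4,4,5,5-tetramethyl-1,3,2-dioxaborolan-2-yl)hex-5-enoate | COC(=O)CCC/C=C/B1OC(C)(C)C(C)(C)O1 | intermediate
16 | methyl (5E,7Z)-7-{(2R)-4-bromo-2-[(2Z)-oct-2-en-1-yl]-5-oxo-2-(triethylsilyloxy)cyclopent-3-en-1-ylidene}hept-5-enoate | CCCCC/C=C\C[C@@]1(O[Si](CC)(CC)CC)C=C(Br)C(=O)/C1=C\C=C\CCCC(=O)OC | intermediate
17 | methyl (5E,7Z)-7-{(2R)-4-bromo-2-hydroxy-2-[(2Z)-oct-2-en-1-yl]-5-oxocyclopent-3-en-1-ylidene}hept-5-enoate | CCCCC/C=C\C[C@@]1(O)C=C(Br)C(=O)/C1=C\C=C\CCCC(=O)OC | intermediate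
18 | methyl (5E,7Z)-7-{(2R)-2-acetoxy-4-bromo-2-[(2Z)-oct-2-en-1-yl]-5-oxocyclopent-3-en-1-ylidene}hept-5-enoate | CCCCC/C=C\C[C@@]1(OC(C)=O)C=C(Br)C(=O)/C1=C\C=C\CCCC(=O)OC | target

Total step count: 13. Longest linear sequence: 12 (steps 1–9 and 11–13).

**Steps most likely to fail**

Step 7. The carbene may attack the side-chain Z-alkene, the base may desilylate the enol ether before cyclopropanation, or the bromoenone may decompose under the basic conditions. The fallback sets out from 9 and separates cyclopropanation from ring enlargement. Et2Zn/CH2I2 (Simmons–Smith type) should give (3S)-3-[(2Z)-oct-2-en-1-yl]-3-(triethylsilyloxy)-1-(trimethylsilyloxy)bicyclo[2.1.0]pentane F1. FeCl3 in DMF should cleave the ring-fusion bond oxidatively to the ring-enlarged (4S)-3-chloro-4-[(2Z)-oct-2-en-1-yl]-4-(triethylsilyloxy)cyclopentan-1-one F2. NaOAc should then eliminate HCl to give (4S)-4-[(2Z)-oct-2-en-1-yl]-4-(triethylsilyloxy)cyclopent-2-en-1-one F3. Nucleophilic epoxidation (H2O2, NaOH, MeOH) should give 4-[(2Z)-oct-2-en-1-yl]-4-(triethylsilyloxy)-6-oxabicyclo[3.1.0]hexan-2-one F4. MgBr2·OEt2 should open F4 at the α-carbon to 2-bromo-3-hydroxy-4-[(2Z)-oct-2-en-1-yl]-4-(triethylsilyloxy)cyclopentan-1-one F5. Its mesylate, 3-bromo-2-[(2Z)-oct-2-en-1-yl]-4-oxo-2-(triethylsilyloxy)cyclopentyl methanesulfonate F6 (MsCl, Et3N), should eliminate by E1cB to rejoin the route at 11.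

Step 6. The two enantiotopic methylenes may be poorly discriminated because both C12 substituents are large, and the silyloxy group may be lost by β-elimination from the enolate. The fallback sets out from 8 and replaces asymmetric induction by resolution. LiN(SiMe3)2/Me3SiCl should give the racemic triethyl({1-[(2Z)-oct-2-en-1-yl]-3-(trimethylsilyloxy)cyclobut-2-en-1-yl}oxy)silane F7. Under the conditions of step 7 it should pass through racemic 5,5-dibromo-3-[(2Z)-oct-2-en-1-yl]-3-(triethylsilyloxy)-1-(trimethylsilyloxy)bicyclo[2.1.0]pentane F8 to racemic 2-bromo-4-[(2Z)-oct-2-en-1-yl]-4-(triethylsilyloxy)cyclopent-2-en-1-one F9. Preparative chromatography on a chiral stationary phase should then deliver the S enantiomer, which is 11.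

Step 9. O-Triflation may lose geometric control (E-triflate) or occur at the ring oxygen, which would show up as the 7E isomer or a misplaced chain after coupling. The fallback sets out from 11 and builds the dienylidene by aldol condensation. The lithium enolate of 11 (LiN(iPr)2, THF, −78 °C) should add to methyl (5E)-7-oxohept-5-enoate F10 to give methyl (5E)-7-{4-bromo-2-[(2Z)-oct-2-en-1-yl]-5-oxo-2-(triethylsilyloxy)cyclopent-3-en-1-yl}-7-hydroxyhept-5-enoate F11. The derived methyl (5E)-7-{4-bromo-2-[(2Z)-oct-2-en-1-yl]-5-oxo-2-(triethylsilyloxy)cyclopent-3-en-1-yl}-7-(methylsulfonyloxy)hept-5-enoate F12 (MsCl, Et3N) should eliminate with DBU to 16 together with its 7E isomer, methyl (5E,7E)-7-{(2R)-4-bromo-2-[(2Z)-oct-2-en-1-yl]-5-oxo-2-(triethylsilyloxy)cyclopent-3-en-1-ylidene}hept-5-enoate F13. F13 is separated and re-equilibrated by irradiation, and the route is rejoined at 16.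

**Further compounds**
F1 | step 7 | (3S)-3-[(2Z)-oct-2-en-1-yl]-3-(triethylsilyloxy)-1-(trimethylsilyloxy)bicyclo[2.1.0]pentane | CCCCC/C=C\C[C@@]1(O[Si](CC)(CC)CC)C2CC2(O[Si](C)(C)C)C1
F2 | step 7 | (4S)-3-chloro-4-[(2Z)-oct-2-en-1-yl]-4-(triethylsilyloxy)cyclopentan-1-one | CCCCC/C=C\C[C@@]1(O[Si](CC)(CC)CC)C(Cl)CC(=O)C1
F3 | step 7 | (4S)-4-[(2Z)-oct-2-en-1-yl]-4-(triethylsilyloxy)cyclopent-2-en-1-one | CCCCC/C=C\C[C@@]1(O[Si](CC)(CC)CC)C=CC(=O)C1
F4 | step 7 | 4-[(2Z)-oct-2-en-1-yl]-4-(triethylsilyloxy)-6-oxabicyclo[3.1.0]hexan-2-one | CCCCC/C=C\C[C@@]1(O[Si](CC)(CC)CC)C2OC2C(=O)C1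
F5 | step 7 | 2-bromo-3-hydroxy-4-[(2Z)-oct-2-en-1-yl]-4-(triethylsilyloxy)cyclopentan-1-one | CCCCC/C=C\C[C@@]1(O[Si](CC)(CC)CC)C(O)C(Br)C(=O)C1
F6 | step 7 | 3-bromo-2-[(2Z)-oct-2-en-1-yl]-4-oxo-2-(triethylsilyloxy)cyclopentyl methanesulfonate | CCCCC/C=C\C[C@@]1(O[Si](CC)(CC)CC)C(OS(C)(=O)=O)C(Br)C(=O)C1
F7 | step 6 | racemic triethyl({1-[(2Z)-oct-2-en-1-yl]-3-(trimethylsilyloxy)cyclobut-2-en-1-yl}oxy)silane | CCCCC/C=C\CC1(O[Si](CC)(CC)CC)C=C(O[Si](C)(C)C)C1
F8 | step 6 | racemic 5,5-dibromo-3-[(2Z)-oct-2-en-1-yl]-3-(triethylsilyloxy)-1-(trimethylsilyloxy)bicyclo[2.1.0]pentane | CCCCC/C=C\CC1(O[Si](CC)(CC)CC)C2C(Br)(Br)C2(O[Si](C)(C)C)C1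
F9 | step 6 | racemic 2-bromo-4-[(2Z)-oct-2-en-1-yl]-4-(triethylsilyloxy)cyclopent-2-en-1-one | CCCCC/C=C\CC1(O[Si](CC)(CC)CC)C=C(Br)C(=O)C1
F10 | step 9 | methyl (5E)-7-oxohept-5-enoate | COC(=O)CCC/C=C/C=O
F11 | step 9 | methyl (5E)-7-{4-bromo-2-[(2Z)-oct-2-en-1-yl]-5-oxo-2-(triethylsilyloxy)cyclopent-3-en-1-yl}-7-hydroxyhept-5-enoate (mixture at C7 and C8) | CCCCC/C=C\C[C@@]1(O[Si](CC)(CC)CC)C=C(Br)C(=O)C1C(O)/C=C/CCCC(=O)OC
F12 | step 9 | methyl (5E)-7-{4-bromo-2-[(2Z)-oct-2-en-1-yl]-5-oxo-2-(triethylsilyloxy)cyclopent-3-en-1-yl}-7-(methylsulfonyloxy)hept-5-enoate | CCCCC/C=C\C[C@@]1(O[Si](CC)(CC)CC)C=C(Br)C(=O)C1C(OS(C)(=O)=O)/C=C/CCCC(=O)OC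
F13 | step 9 | methyl (5E,7E)-7-{(2R)-4-bromo-2-[(2Z)-oct-2-en-1-yl]-5-oxo-2-(triethylsilyloxy)cyclopent-3-en-1-ylidene}hept-5-enoate | CCCCC/C=C\C[C@@]1(O[Si](CC)(CC)CC)C=C(Br)C(=O)/C1=C/C=C/CCCC(=O)OC
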